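**Plan**

1. Ring numbering used throughout: C1 (CH–O–isovaleryl), C2 (CH2), C3 (=CH), C4 (=C–Me), C5 (CH–CH2OAr), C6 (CMe2). Retrosynthetic cuts, in order: the ArO–CH2 ether (umbelliferone, attached last), the ring bond C2–C3, then C5–C6 and C1–C2 of the open chain.
2. Enabling feature: C2 is the only ring CH2 and lies between the vinylic C3–H and the ester-bearing C1, whose other neighbour is the quaternary C6. Opened at C2–C3, the target is an enol isovalerate (C1=C2H2) facing a C3 vinyl radical; one 6-endo closure makes the only carbocycle, fixes the C3=C4 alkene and creates C1 with its ester already on oxygen.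
3. Forward: Wittig enal → α-silyl allylic alcohol (PhMe2Si marks the future C3) → isobutyrate → Ireland–Claisen (C5–C6, quaternary C6) → MeLi (adds C2) → iododesilylation → enol isovalerate → tin-hydride ring closure → desilylation → Mitsunobu with 7-hydroxycoumarin.
4. Stereochemistry: the carbinol centre set by asymmetric hydrogenation of an acylsilane is relayed to C5 through the chair Ireland–Claisen transition state; C1 arises in the ring closure by hydrogen delivery to the ring radical under control of C5 (cis).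
5. Helpers and their removal: PhMe2Si (stereochemical relay and handle on C3) is exchanged for iodine, which is lost in the ring closure; TBS (tert-butyldimethylsilyl) masks the primary alcohol until the coumarin is attached.

Key step: step 10

Assumption: the (S)-tolbinap catalyst in step 4 is taken to give the (R)-carbinol (silyl group as the larger flank); if the sense is opposite, the (R)-ligand is used and nothing else changes.

**Route**

Step 1
Reactants: 1 2-[(tert-butyldimethylsilyl)oxy]acetaldehyde; 2 2-(triphenyl-λ5-phosphanylidene)propanal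
Product: 3 (2E)-4-[(tert-butyldimethylsilyl)oxy]-2-methylbut-2-enal
Conditions: PhH, 80 °C
Reagents that add atoms: none
Why: Wittig olefination with a stabilised formyl ylide, which should give the E-trisubstituted enal under thermodynamic control.

Step 2
Reactants: 3 (2E)-4-[(tert-butyldimethylsilyl)oxy]-2-methylbut-2-enal
Product: 4 rac-(2E)-4-[(tert-butyldimethylsilyl)oxy]-1-[dimethyl(phenyl)silyl]-2-methylbut-2-en-1-ol
Conditions: PhMe2SiLi, THF, −78 °C; then AcOH
Reagents that add atoms: dimethyl(phenyl)silyllithium, [Li][Si](C)(C)c1ccccc1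
Why: 1,2-addition of a silyllithium to an aldehyde; the hard silyl anion should attack the formyl carbon of the α-branched enal, and the lithium alkoxide resists Brook rearrangement at −78 °C (no stereocontrol needed, the centre is erased in step 3).

Step 3
Reactants: 4 rac-(2E)-4-[(tert-butyldimethylsilyl)oxy]-1-[dimethyl(phenyl)silyl]-2-methylbut-2-en-1-ol
Product: 5 (2E)-4-[(tert-butyldimethylsilyl)oxy]-1-[dimethyl(phenyl)silyl]-2-methylbut-2-en-1-one
Conditions: (COCl)2, DMSO, CH2Cl2, −78 °C; Et3N, −78 → 0 °C
Reagents that add atoms: none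
Why: Swern oxidation, the standard non-ionising way from α-hydroxysilanes to acylsilanes, which avoids Brook rearrangement.

Step 4
Reactants: 5 (2E)-4-[(tert-butyldimethylsilyl)oxy]-1-[dimethyl(phenyl)silyl]-2-methylbut-2-en-1-one
Product: 6 (1R,2E)-4-[(tert-butyldimethylsilyl)oxy]-1-[dimethyl(phenyl)silyl]-2-methylbut-2-en-1-ol
Conditions: RuCl2[(S)-tolbinap](pica) (cat.), t-BuOK (cat.), H2 (10 atm), EtOH, 25 °C (tolbinap = 2,2′-bis(di-p-tolylphosphino)-1,1′-binaphthyl, pica = 2-picolylamine)
Reagents that add atoms: none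
Why: asymmetric hydrogenation of an acylsilane carbonyl with a bifunctional ruthenium diphosphine/amine catalyst, which should reduce C=O in preference to C=C and set the carbinol centre as R by differentiating the silyl and alkenyl flanks.

Step 5
Reactants: 6 (1R,2E)-4-[(tert-butyldimethylsilyl)oxy]-1-[dimethyl(phenyl)silyl]-2-methylbut-2-en-1-ol
Product: 7 (1R,2E)-4-[(tert-butyldimethylsilyl)oxy]-1-[dimethyl(phenyl)silyl]-2-methylbut-2-en-1-yl 2-methylpropanoate
Conditions: (i-PrCO)2O, Et3N, DMAP (cat.), CH2Cl2, 0 °C → rt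
Reagents that add atoms: 2-methylpropanoic anhydride, CC(C)C(=O)OC(=O)C(C)C
Why: DMAP-catalysed acylation of a secondary alcohol under conditions that form no free alkoxide, so the C–Si/C–O stereocentre is untouched.

Step 6
Reactants: 7 (1R,2E)-4-[(tert-butyldimethylsilyl)oxy]-1-[dimethyl(phenyl)silyl]-2-methylbut-2-en-1-yl 2-methylpropanoate
Product: 10 (3R,4E)-3-{[(tert-butyldimethylsilyl)oxy]methyl}-5-[dimethyl(phenyl)silyl]-2,2,4-trimethylpent-4-enoic acid, via silyl ketene acetal 8 (not isolated), via trimethylsilyl ester 9 (not isolated)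
Conditions: LiN(i-Pr)2, THF, −78 °C; TMSCl; −78 → 50 °C; then H2O
Reagents that add atoms: none
Why: Ireland–Claisen rearrangement; the isobutyrate ketene acetal has no enolate geometry, and the chair transition state with the silyl group equatorial relays the carbinol centre suprafacially to C5, builds the C5–C6 bond with the quaternary CMe2 carbon and gives the E-vinylsilane.

Step 7
Reactants: 10 (3R,4E)-3-{[(tert-butyldimethylsilyl)oxy]methyl}-5-[dimethyl(phenyl)silyl]-2,2,4-trimethylpent-4-enoic acid
Product: 11 (4R,5E)-4-{[(tert-butyldimethylsilyl)oxy]methyl}-6-[dimethyl(phenyl)silyl]-3,3,5-trimethylhex-5-en-2-one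
Conditions: MeLi (3 equiv), Et2O, 0 °C → rt; then cold 1 M HCl
Reagents that add atoms: methyllithium, [Li]C
Why: methyl ketone synthesis from a carboxylic acid with an organolithium; the dilithium gem-diolate should collapse to the ketone only on work-up, and the quaternary α-carbon rules out enolisation or epimerisation.

Step 8
Reactants: 11 (4R,5E)-4-{[(tert-butyldimethylsilyl)oxy]methyl}-6-[dimethyl(phenyl)silyl]-3,3,5-trimethylhex-5-en-2-one
Product: 12 (4R,5E)-4-{[(tert-butyldimethylsilyl)oxy]methyl}-6-iodo-3,3,5-trimethylhex-5-en-2-one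
Conditions: NIS, (CF3)2CHOH, 0 °C
Reagents that add atoms: N-iodosuccinimide, O=C1CCC(=O)N1I
Why: electrophilic ipso-iododesilylation of a vinylsilane; iodine should attack the silyl-bearing carbon because this gives a tertiary β-silyl cation, and the geometry of the iodide (retention expected) does not matter for step 10.

Step 9
Reactants: 12 (4R,5E)-4-{[(tert-butyldimethylsilyl)oxy]methyl}-6-iodo-3,3,5-trimethylhex-5-en-2-one
Product: 14 (4R,5E)-4-{[(tert-butyldimethylsilyl)oxy]methyl}-6-iodo-3,3,5-trimethylhexa-1,5-dien-2-yl 3-methylbutanoate, via potassium enolate 13 (not isolated)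
Conditions: KN(SiMe3)2, THF, −78 °C; then (i-BuCO)2O, −78 → 0 °C
Reagents that add atoms: 3-methylbutanoic anhydride, CC(C)CC(=O)OC(=O)CC(C)C
Why: O-acylation of a ketone enolate with an anhydride (enol ester formation); only the methyl group can enolise because the other α-carbon is quaternary, and the hindered potassium enolate should acylate on oxygen, which puts the isovalerate of the target in place.

Step 10
Reactants: 14 (4R,5E)-4-{[(tert-butyldimethylsilyl)oxy]methyl}-6-iodo-3,3,5-trimethylhexa-1,5-dien-2-yl 3-methylbutanoate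
Product: 17 (1R,5S)-5-{[(tert-butyldimethylsilyl)oxy]methyl}-4,6,6-trimethylcyclohex-3-en-1-yl 3-methylbutanoate, via vinyl radical 15 (not isolated), via ring radical 16 (not isolated)
Conditions: Bu3SnH (syringe pump), AIBN (cat.), PhH (high dilution), 80 °C
Reagents that add atoms: none
Why: Bu3Sn• abstracts iodine from C3 to give a σ-vinyl radical that inverts freely, so the E geometry of 14 is irrelevant; the radical adds to the unsubstituted CH2 terminus (C2) of the enol isovalerate and the resulting tertiary α-acyloxy radical at C1 takes hydrogen from Bu3SnH. The closest known reaction type is the tin-hydride vinyl radical cyclisation onto a 1,1-disubstituted alkene. The single ring closes in the 6-endo-trig mode: the 5-exo alternative would have to bond C3 to the fully substituted enol carbon next to the quaternary C6, and any 5-exo adduct can still reach the same six-membered radical by the homoallyl/cyclopropylcarbinyl radical rearrangement while the stannane is kept dilute. The new stereocentre C1 is controlled by C5: hydrogen should be delivered on the face away from a pseudoaxial CH2OTBS group, or axially if that group is pseudoequatorial, and both paths place the ester cis to the C5 substituent. The step needs ring closure to outrun direct reduction and 1,5-hydrogen transfer from the gem-dimethyl group, which slow stannane addition at high dilution and the unhindered, electron-rich CH2 terminus should secure; the alkene stays at C3=C4 because C3 carried the radical.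

Step 11
Reactants: 17 (1R,5S)-5-{[(tert-butyldimethylsilyl)oxy]methyl}-4,6,6-trimethylcyclohex-3-en-1-yl 3-methylbutanoate
Product: 18 (1R,5S)-5-(hydroxymethyl)-4,6,6-trimethylcyclohex-3-en-1-yl 3-methylbutanoate
Conditions: HF·pyridine, THF, 0 °C → rt
Reagents that add atoms: none
Why: fluoride-mediated cleavage of a primary silyl ether; buffered HF·pyridine should leave the ester and the trisubstituted alkene untouched.

Step 12
Reactants: 18 (1R,5S)-5-(hydroxymethyl)-4,6,6-trimethylcyclohex-3-en-1-yl 3-methylbutanoate; 19 7-hydroxy-2H-chromen-2-one (umbelliferone)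
Product: 20 (1R,5S)-4,6,6-trimethyl-5-{[(2-oxo-2H-chromen-7-yl)oxy]methyl}cyclohex-3-en-1-yl 3-methylbutanoate
Conditions: PPh3, DIAD, THF, 0 °C → rt
Reagents that add atoms: none
Why: Mitsunobu etherification; the acidic phenol should displace the oxyphosphonium group at the primary CH2 (not a stereocentre), and attaching the coumarin last keeps its lactone away from organolithiums, amide bases and tin radicals.

**Compound list**

1 | 2-[(tert-butyldimethylsilyl)oxy]acetaldehyde | O=CCO[Si](C)(C)C(C)(C)C | starting material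
2 | 2-(triphenyl-λ5-phosphanylidene)propanal | CC(C=O)=P(c1ccccc1)(c1ccccc1)c1ccccc1 | starting material
3 | (2E)-4-[(tert-butyldimethylsilyl)oxy]-2-methylbut-2-enal | O=C/C(C)=C/CO[Si](C)(C)C(C)(C)C | intermediate
4 | rac-(2E)-4-[(tert-butyldimethylsilyl)oxy]-1-[dimethyl(phenyl)silyl]-2-methylbut-2-en-1-ol | C[Si](C)(c1ccccc1)C(O)/C(C)=C/CO[Si](C)(C)C(C)(C)C | intermediate
5 | (2E)-4-[(tert-butyldimethylsilyl)oxy]-1-[dimethyl(phenyl)silyl]-2-methylbut-2-en-1-one | C[Si](C)(c1ccccc1)C(=O)/C(C)=C/CO[Si](C)(C)C(C)(C)C | intermediate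
6 | (1R,2E)-4-[(tert-butyldimethylsilyl)oxy]-1-[dimethyl(phenyl)silyl]-2-methylbut-2-en-1-ol | C[Si](C)(c1ccccc1)[C@@H](O)/C(C)=C/CO[Si](C)(C)C(C)(C)C | intermediate
7 | (1R,2E)-4-[(tert-butyldimethylsilyl)oxy]-1-[dimethyl(phenyl)silyl]-2-methylbut-2-en-1-yl 2-methylpropanoate | CC(C)C(=O)O[C@H]([Si](C)(C)c1ccccc1)/C(C)=C/CO[Si](C)(C)C(C)(C)C | intermediate
8 | silyl ketene acetal: 1-{[(1R,2E)-4-[(tert-butyldimethylsilyl)oxy]-1-[dimethyl(phenyl)silyl]-2-methylbut-2-en-1-yl]oxy}-2-methyl-1-[(trimethylsilyl)oxy]prop-1-ene | CC(C)=C(O[Si](C)(C)C)O[C@H]([Si](C)(C)c1ccccc1)/C(C)=C/CO[Si](C)(C)C(C)(C)C | intermediate (not isolated)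
9 | trimethylsilyl (3R,4E)-3-{[(tert-butyldimethylsilyl)oxy]methyl}-5-[dimethyl(phenyl)silyl]-2,2,4-trimethylpent-4-enoate | C[Si](C)(C)OC(=O)C(C)(C)[C@@H](CO[Si](C)(C)C(C)(C)C)/C(C)=C/[Si](C)(C)c1ccccc1 | intermediate (not isolated)
10 | (3R,4E)-3-{[(tert-butyldimethylsilyl)oxy]methyl}-5-[dimethyl(phenyl)silyl]-2,2,4-trimethylpent-4-enoic acid | OC(=O)C(C)(C)[C@@H](CO[Si](C)(C)C(C)(C)C)/C(C)=C/[Si](C)(C)c1ccccc1 | intermediate
11 | (4R,5E)-4-{[(tert-butyldimethylsilyl)oxy]methyl}-6-[dimethyl(phenyl)silyl]-3,3,5-trimethylhex-5-en-2-one | CC(=O)C(C)(C)[C@@H](CO[Si](C)(C)C(C)(C)C)/C(C)=C/[Si](C)(C)c1ccccc1 | intermediate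
12 | (4R,5E)-4-{[(tert-butyldimethylsilyl)oxy]methyl}-6-iodo-3,3,5-trimethylhex-5-en-2-one | CC(=O)C(C)(C)[C@@H](CO[Si](C)(C)C(C)(C)C)/C(C)=C/I | intermediate
13 | potassium enolate of 12: potassium (4R,5E)-4-{[(tert-butyldimethylsilyl)oxy]methyl}-6-iodo-3,3,5-trimethylhexa-1,5-dien-2-olate | C=C([O-])C(C)(C)[C@@H](CO[Si](C)(C)C(C)(C)C)/C(C)=C/I.[K+] | intermediate (not isolated)
14 | (4R,5E)-4-{[(tert-butyldimethylsilyl)oxy]methyl}-6-iodo-3,3,5-trimethylhexa-1,5-dien-2-yl 3-methylbutanoate | C=C(OC(=O)CC(C)C)C(C)(C)[C@@H](CO[Si](C)(C)C(C)(C)C)/C(C)=C/I | intermediate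
15 | vinyl radical: 14 with the iodine removed and the unpaired electron on the terminal vinylic carbon (future C3) | C=C(OC(=O)CC(C)C)C(C)(C)[C@@H](CO[Si](C)(C)C(C)(C)C)C(C)=[CH] | intermediate (not isolated)
16 | ring radical: (5S)-5-{[(tert-butyldimethylsilyl)oxy]methyl}-4,6,6-trimethyl-1-[(3-methylbutanoyl)oxy]cyclohex-3-en-1-yl radical | CC1=CC[C](OC(=O)CC(C)C)C(C)(C)[C@H]1CO[Si](C)(C)C(C)(C)C | intermediate (not isolated)
17 | (1R,5S)-5-{[(tert-butyldimethylsilyl)oxy]methyl}-4,6,6-trimethylcyclohex-3-en-1-yl 3-methylbutanoate | CC1=CC[C@@H](OC(=O)CC(C)C)C(C)(C)[C@H]1CO[Si](C)(C)C(C)(C)C | intermediate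
18 | (1R,5S)-5-(hydroxymethyl)-4,6,6-trimethylcyclohex-3-en-1-yl 3-methylbutanoate | CC1=CC[C@@H](OC(=O)CC(C)C)C(C)(C)[C@H]1CO | intermediate
19 | 7-hydroxy-2H-chromen-2-one (umbelliferone) | O=c1ccc2ccc(O)cc2o1 | starting material
20 | (1R,5S)-4,6,6-trimethyl-5-{[(2-oxo-2H-chromen-7-yl)oxy]methyl}cyclohex-3-en-1-yl 3-methylbutanoate | CC1=CC[C@@H](OC(=O)CC(C)C)C(C)(C)[C@H]1COc1ccc2ccc(=O)oc2c1 | target

**Count and risks**

Total step count: 12. Longest linear sequence: 12 steps (1 → 20).

Steps most likely to fail: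

Step 10. The vinyl radical may be reduced, or may take a hydrogen from the gem-dimethyl group, before it closes the ring, and hydrogen delivery to the C1 radical may show poor facial selectivity. The fallback sets out from 11 and comes back at 17. Iododesilylation with inversion (ICl, CH2Cl2, −78 °C, then KF·2H2O, DMSO) passes through the anti adduct (4S)-4-{[(tert-butyldimethylsilyl)oxy]methyl}-5-chloro-6-[dimethyl(phenyl)silyl]-6-iodo-3,3,5-trimethylhexan-2-one F1 and should give the (Z)-iodo ketone (4R,5Z)-4-{[(tert-butyldimethylsilyl)oxy]methyl}-6-iodo-3,3,5-trimethylhex-5-en-2-one F2. With the iodine now cis to the chain, palladium-catalysed intramolecular coupling of the ketone enolate with the alkenyl iodide (Pd(PPh3)4, t-BuOK, THF/t-BuOH, rt; only the methyl side can enolise) closes the same C2–C3 bond to the β,γ-unsaturated ring ketone (3S)-3-{[(tert-butyldimethylsilyl)oxy]methyl}-2,2,4-trimethylcyclohex-4-en-1-one F3. NaBH4 in MeOH at −20 °C should add hydride anti to the C5 substituent and give the cis alcohol (1R,5S)-5-{[(tert-butyldimethylsilyl)oxy]methyl}-4,6,6-trimethylcyclohex-3-en-1-ol F4, and (i-BuCO)2O, Et3N, DMAP returns to 17.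

Step 9. The enolate may acylate on carbon, or the amide base may trigger α-elimination at the iodoalkene. The fallback sets out from 12 and comes back at 17. Soft enolisation (TMSOTf, Et3N, CH2Cl2, 0 °C) should give the silyl enol ether (4R,5E)-4-{[(tert-butyldimethylsilyl)oxy]methyl}-6-iodo-3,3,5-trimethyl-2-[(trimethylsilyl)oxy]hexa-1,5-diene F5. The same tin-hydride ring closure (Bu3SnH, AIBN, PhH, 80 °C) onto this acceptor should give (1R,5S)-5-{[(tert-butyldimethylsilyl)oxy]methyl}-4,6,6-trimethylcyclohex-3-en-1-yl trimethylsilyl ether F6. K2CO3 in MeOH removes only the secondary trimethylsilyl group to give the alcohol F4 already described, and acylation with (i-BuCO)2O, Et3N, DMAP returns to 17, so the ester is introduced after the ring closure instead of before it.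

Step 12. Displacement at the β-branched, neopentyl-like CH2 may be too slow, so that the activated alcohol decomposes or eliminates. The fallback sets out from 18 and comes back at 20. The aryl–oxygen bond is formed instead of the alkyl–oxygen bond: palladium-catalysed C–O cross-coupling of 18 with commercial 7-bromo-2H-chromen-2-one ([(allyl)PdCl]2, RockPhos, Cs2CO3, toluene, 90 °C) should give 20 directly and makes no new compound (F0).

**Further compounds**

F1 | step 10 | (4S)-4-{[(tert-butyldimethylsilyl)oxy]methyl}-5-chloro-6-[dimethyl(phenyl)silyl]-6-iodo-3,3,5-trimethylhexan-2-one (anti ICl adduct of 11, both alkene faces, same spatial arrangement at C4 as in 11) | CC(=O)C(C)(C)[C@@H](CO[Si](C)(C)C(C)(C)C)C(C)(Cl)C(I)[Si](C)(C)c1ccccc1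
F2 | step 10 | (4R,5Z)-4-{[(tert-butyldimethylsilyl)oxy]methyl}-6-iodo-3,3,5-trimethylhex-5-en-2-one | CC(=O)C(C)(C)[C@@H](CO[Si](C)(C)C(C)(C)C)/C(C)=C\I
F3 | step 10 | (3S)-3-{[(tert-butyldimethylsilyl)oxy]methyl}-2,2,4-trimethylcyclohex-4-en-1-one | CC1=CCC(=O)C(C)(C)[C@H]1CO[Si](C)(C)C(C)(C)C
F4 | step 10 | (1R,5S)-5-{[(tert-butyldimethylsilyl)oxy]methyl}-4,6,6-trimethylcyclohex-3-en-1-ol | CC1=CC[C@@H](O)C(C)(C)[C@H]1CO[Si](C)(C)C(C)(C)C
F5 | step 9 | (4R,5E)-4-{[(tert-butyldimethylsilyl)oxy]methyl}-6-iodo-3,3,5-trimethyl-2-[(trimethylsilyl)oxy]hexa-1,5-diene | C=C(O[Si](C)(C)C)C(C)(C)[C@@H](CO[Si](C)(C)C(C)(C)C)/C(C)=C/I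
F6 | step 9 | (1R,5S)-5-{[(tert-butyldimethylsilyl)oxy]methyl}-4,6,6-trimethylcyclohex-3-en-1-yl trimethylsilyl ether | CC1=CC[C@@H](O[Si](C)(C)C)C(C)(C)[C@H]1CO[Si](C)(C)C(C)(C)C
F0 | step 12 | none | none
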